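The route rests on opening ring A (the NH indole) at N1–C2 and at C3–Br. This leads back to an aniline with a trimethylsilylethynyl group ortho to NH2, ring B bound through N1' on the next carbon, and the future C5 bromine in place. Catalytic PdBr2 with CuBr2 closes the pyrrole ring and turns the resulting C3–palladium bond into C3–Br in one operation. The step exploits the single difference between the two pyrrole rings: Br on C3 of ring A, H on C3' of ring B. Bromine is placed by ring closure, not by competition between two β-carbons. Accordingly, ring B is attached only after the arene bromine is set.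

Key step: step 9

Assumption: the target SMILES carries no descriptor for the hindered C4–N1' axis and the molecule has no stereocentre, so the racemate is made and no step controls that axis.

Step 1
Reactants: 1 2,6-dibromo-4-methoxyaniline
Product: 3 1,3-dibromo-2-fluoro-5-methoxybenzene, via arenediazonium tetrafluoroborate 2 (not isolated)
Conditions: NOBF4 (1.1 equiv), 1,2-dichlorobenzene, 0 °C → rt, then 120 °C
Reagents that add atoms: nitrosonium tetrafluoroborate, N#[O+].F[B-](F)(F)F
Why: Balz–Schiemann fluorodediazoniation, in which NOBF4 diazotises even this weakly basic aniline without water, heating 2 releases N2 while BF4− hands fluoride to the aryl cation, and the symmetry of 1 places fluorine between the two bromines with no regiochemical choice.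

Step 2
Reactants: 3 1,3-dibromo-2-fluoro-5-methoxybenzene
Product: 5 3-bromo-2-fluoro-5-methoxybenzaldehyde, via arylmagnesium chloride 4 (not isolated)
Conditions: i-PrMgCl·LiCl (1.05 equiv), THF, −20 °C; DMF, −20 °C → rt; 1 M HCl
Reagents that add atoms: N,N-dimethylformamide, CN(C)C=O
Why: Bromine–magnesium exchange followed by Bouveault formylation, where the ortho fluorine speeds the exchange, the two bromines are equivalent, the electron-rich 4 resists a second exchange, and −20 °C keeps 4 from collapsing to an aryne.

Step 3
Reactants: 5 3-bromo-2-fluoro-5-methoxybenzaldehyde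
Product: 6 3-bromo-2-fluoro-5-methoxy-6-nitrobenzaldehyde
Conditions: HNO3 (100 %, 1.1 equiv), conc. H2SO4, −10 → 0 °C
Reagents that add atoms: nitric acid, O[N+](=O)[O-]
Why: Electrophilic aromatic nitration, in which OMe directs to its two ortho carbons (its para carbon bears F) and C6 is preferred to C4 because it lies para rather than ortho to bromine, in line with the known preference of 3-methoxybenzaldehydes for nitration between CHO and OMe.

Step 4
Reactants: 7 5-bromooxindole (5-bromo-1,3-dihydro-2H-indol-2-one)
Product: 8 2,5-dibromo-1H-indole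
Conditions: POBr3 (1.5 equiv), imidazole (1.2 equiv), ClCH2CH2Cl, 80 °C; used at once in step 5
Reagents that add atoms: phosphoryl bromide, O=P(Br)(Br)Br
Why: Vilsmeier-type deoxybromination of a lactam, in which POBr3 activates the carbonyl oxygen, bromide adds at C2, loss of the phosphorus acid and of a C3 proton aromatises the ring, and imidazole buffers the acid that would degrade 8.

Step 5
Reactants: 6 3-bromo-2-fluoro-5-methoxy-6-nitrobenzaldehyde; 8 2,5-dibromo-1H-indole
Product: 9 3-bromo-2-(2,5-dibromo-1H-indol-1-yl)-5-methoxy-6-nitrobenzaldehyde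
Conditions: Cs2CO3 (1.5 equiv), DMF, 0 °C → rt (50 °C if slow), dark
Reagents that add atoms: none
Why: Nucleophilic aromatic substitution by addition–elimination, in which the caesium indolide of 8 (N-selective in DMF) adds at C2 of 6, the ortho CHO takes up the charge with inductive help from ortho Br and meta NO2, and fluoride leaves far faster than the bromide para to NO2 could (element effect, reinforced because CHO and OMe twist that nitro group out of conjugation).

Step 6
Reactants: 9 3-bromo-2-(2,5-dibromo-1H-indol-1-yl)-5-methoxy-6-nitrobenzaldehyde; 10 dimethyl (1-diazo-2-oxopropyl)phosphonate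
Product: 11 2,5-dibromo-1-(6-bromo-2-ethynyl-4-methoxy-3-nitrophenyl)-1H-indole
Conditions: K2CO3 (2 equiv), MeOH/THF 1:1, 0 °C → rt
Reagents that add atoms: dimethyl (1-diazo-2-oxopropyl)phosphonate 10, CC(=O)C(=[N+]=[N-])P(=O)(OC)OC
Why: Seyferth–Gilbert homologation in the Ohira–Bestmann variant, in which methanolysis of 10 frees the diazomethylphosphonate anion, this adds to the electron-poor aldehyde, and Horner–Wadsworth–Emmons-type elimination, loss of N2 and a 1,2-hydride shift give the alkyne under carbonate conditions too mild to displace the aryl bromide or ring B.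

Step 7
Reactants: 11 2,5-dibromo-1-(6-bromo-2-ethynyl-4-methoxy-3-nitrophenyl)-1H-indole; 12 chlorotrimethylsilane
Product: 14 2,5-dibromo-1-{6-bromo-4-methoxy-3-nitro-2-[(trimethylsilyl)ethynyl]phenyl}-1H-indole, via lithium acetylide 13 (not isolated)
Conditions: LiN(SiMe3)2 (1.1 equiv), THF, −78 °C; Me3SiCl (1.3 equiv), −78 → 0 °C
Reagents that add atoms: chlorotrimethylsilane 12, C[Si](C)(C)Cl
Why: C-silylation of a terminal alkyne by deprotonation and trapping, since the hindered amide base removes only the acetylenic proton at −78 °C, does not add to the nitroarene and, unlike an alkyllithium, does not exchange with the aryl bromides.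

Step 8
Reactants: 14 2,5-dibromo-1-{6-bromo-4-methoxy-3-nitro-2-[(trimethylsilyl)ethynyl]phenyl}-1H-indole
Product: 15 4-bromo-3-(2,5-dibromo-1H-indol-1-yl)-6-methoxy-2-[(trimethylsilyl)ethynyl]aniline
Conditions: Fe powder (6 equiv), NH4Cl (8 equiv), EtOH/H2O 4:1, 70 °C
Reagents that add atoms: none
Why: Béchamp-type nitro reduction by electron transfer from iron at near-neutral pH, a method known to spare aryl and heteroaryl bromides, alkynes and alkynylsilanes, which catalytic hydrogenation would not.

Step 9
Reactants: 15 4-bromo-3-(2,5-dibromo-1H-indol-1-yl)-6-methoxy-2-[(trimethylsilyl)ethynyl]aniline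
Product: 17 3,5-dibromo-4-(2,5-dibromo-1H-indol-1-yl)-7-methoxy-2-(trimethylsilyl)-1H-indole, via 3-indolylpalladium bromide 16 (not isolated)
Conditions: PdBr2 (10 mol %), CuBr2 (2.2 equiv), ClCH2CH2Cl, rt; prompt aq. NaHCO3 work-up
Reagents that add atoms: copper dibromide, Br[Cu]Br
Why: PdBr2 binds the alkyne, the free NH2 adds anti to the metal at the silicon-bearing carbon to form N1–C2, loss of HBr leaves 16, and CuBr2 transfers bromide to that carbon (C3–Br) while handing PdBr2 back, two CuBr2 ending as CuBr. The reaction type is the known aminopalladation–halodepalladation of free 2-alkynylanilines with a palladium dihalide and a copper dihalide to 3-halo-1H-indoles, and silyl-capped alkynes are accepted partners in the related halocyclisations that give 3-halo-2-silylindoles. The pyrrole ring of ring A closes in the 5-endo-dig mode, the only one the ortho geometry allows, which puts the metal, and hence bromine, on the carbon bound to the arene. No stereocentre is created and the C4–N1' axis stays racemic. The step needs C3 over C3' and intact C–Br bonds: bromine follows the C–Pd bond, ring B is a poor substrate for CuBr2 because two bromines and the twisted N-aryl group lower its nucleophilicity, the position para to NH2 that CuBr2 would otherwise attack is already brominated, and palladium stays divalent so that oxidative addition into C–Br has no entry. The SiMe3 cap keeps the alkyne from forming a copper acetylide and dimerising, and any early loss of it to the HBr released only anticipates step 10.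

Step 10
Reactants: 17 3,5-dibromo-4-(2,5-dibromo-1H-indol-1-yl)-7-methoxy-2-(trimethylsilyl)-1H-indole
Product: 18 3,5-dibromo-4-(2,5-dibromo-1H-indol-1-yl)-7-methoxy-1H-indole (target)
Conditions: Bu4NF (1 M in THF, ca. 5 % H2O, 1.5 equiv), THF, 0 °C → rt
Reagents that add atoms: none
Why: Fluoride-induced protodesilylation, in which fluoride attacks the small SiMe3 group, the C2 carbanion equivalent (stabilised by the ring nitrogen and the C3 bromine) is protonated by the water in the reagent, and the non-acidic medium avoids C3 protonation, the path by which 3-bromoindoles lose or shift bromine.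

Compound list
1 | 2,6-dibromo-4-methoxyaniline | COc1cc(Br)c(N)c(Br)c1 | starting material
2 | 2,6-dibromo-4-methoxybenzenediazonium tetrafluoroborate | COc1cc(Br)c([N+]#N)c(Br)c1.F[B-](F)(F)F | intermediate
3 | 1,3-dibromo-2-fluoro-5-methoxybenzene | COc1cc(Br)c(F)c(Br)c1 | intermediate
4 | (3-bromo-2-fluoro-5-methoxyphenyl)magnesium chloride | COc1cc(Br)c(F)c([Mg]Cl)c1 | intermediate
5 | 3-bromo-2-fluoro-5-methoxybenzaldehyde | COc1cc(Br)c(F)c(C=O)c1 | intermediate
6 | 3-bromo-2-fluoro-5-methoxy-6-nitrobenzaldehyde | COc1cc(Br)c(F)c(C=O)c1[N+](=O)[O-] | intermediate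
7 | 5-bromooxindole | O=C1Cc2cc(Br)ccc2N1 | starting material
8 | 2,5-dibromo-1H-indole | Brc1cc2cc(Br)ccc2[nH]1 | intermediate
9 | 3-bromo-2-(2,5-dibromo-1H-indol-1-yl)-5-methoxy-6-nitrobenzaldehyde | COc1cc(Br)c(-n2c(Br)cc3cc(Br)ccc32)c(C=O)c1[N+](=O)[O-] | intermediate
10 | dimethyl (1-diazo-2-oxopropyl)phosphonate | CC(=O)C(=[N+]=[N-])P(=O)(OC)OC | starting material
11 | 2,5-dibromo-1-(6-bromo-2-ethynyl-4-methoxy-3-nitrophenyl)-1H-indole | COc1cc(Br)c(-n2c(Br)cc3cc(Br)ccc32)c(C#C)c1[N+](=O)[O-] | intermediate
12 | chlorotrimethylsilane | C[Si](C)(C)Cl | starting material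
13 | lithium acetylide of 11 | COc1cc(Br)c(-n2c(Br)cc3cc(Br)ccc32)c(C#C[Li])c1[N+](=O)[O-] | intermediate
14 | 2,5-dibromo-1-{6-bromo-4-methoxy-3-nitro-2-[(trimethylsilyl)ethynyl]phenyl}-1H-indole | COc1cc(Br)c(-n2c(Br)cc3cc(Br)ccc32)c(C#C[Si](C)(C)C)c1[N+](=O)[O-] | intermediate
15 | 4-bromo-3-(2,5-dibromo-1H-indol-1-yl)-6-methoxy-2-[(trimethylsilyl)ethynyl]aniline | COc1cc(Br)c(-n2c(Br)cc3cc(Br)ccc32)c(C#C[Si](C)(C)C)c1N | intermediate
16 | [5-bromo-4-(2,5-dibromo-1H-indol-1-yl)-7-methoxy-2-(trimethylsilyl)-1H-indol-3-yl]palladium bromide | COc1cc(Br)c(-n2c(Br)cc3cc(Br)ccc32)c2c([Pd]Br)c([Si](C)(C)C)[nH]c12 | intermediate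
17 | 3,5-dibromo-4-(2,5-dibromo-1H-indol-1-yl)-7-methoxy-2-(trimethylsilyl)-1H-indole | COc1cc(Br)c(-n2c(Br)cc3cc(Br)ccc32)c2c(Br)c([Si](C)(C)C)[nH]c12 | intermediate
18 | 3,5-dibromo-4-(2,5-dibromo-1H-indol-1-yl)-7-methoxy-1H-indole | COc1cc(Br)c(-n2c(Br)cc3cc(Br)ccc32)c2c(Br)c[nH]c12 | target

Total step count: 10. Longest linear sequence: 9 (steps 1–3 and 5–10, from 1). Step 4 is a one-step side branch.

Steps most likely to fail

Step 9.
- **What may go wrong:** The amine may add slowly to a silyl-capped alkyne that is walled in by ring B. The C3–palladium bond may capture a proton before bromide transfer. Surplus CuBr2 may slowly brominate ring B.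
- **Fallback (from 15, back at 18):** Ring closure and bromination are separated. CuI in DMF at 100 °C cyclises 15 with loss of the silyl group to 5-bromo-4-(2,5-dibromo-1H-indol-1-yl)-7-methoxy-1H-indole F1. One equivalent of N-bromosuccinimide in THF at −78 °C then brominates C3 of ring A. This relies on the NH, methoxy-bearing indole being more nucleophilic than the N-aryl, doubly brominated ring B. Steps 9 and 10 are both replaced.

Step 5.
- **What may go wrong:** Addition may be slow at a carbon flanked by CHO and Br. The bromide para to the nitro group, or the nitro group itself, may be displaced in competition. Compound 8 may decay in basic DMF.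
- **Fallback (from 8, back at 9):** The coupling is run base-free with a silicon relay. Compound 8 is N-silylated (NaH, Me3SiCl, THF) to 2,5-dibromo-1-(trimethylsilyl)-1H-indole F2, which is combined with 6 and catalytic CsF in DMF. Fluoride frees the indolide in low concentration. Only substitution at the C–F carbon returns the fluoride that carries the chain, so attack elsewhere cannot propagate. Si–F bond formation supplies the driving force.

Step 1.
- **What may go wrong:** Thermolysis of the methoxy-stabilised diazonium salt may lead to hydrodediazoniation, tar formation or arylation of the solvent.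
- **Fallback (from 1, back at 3):** The polarity of the fluorination is reversed. Compound 1 is diazotised to 2 as before, but 2 is quenched with KI at rt to 1,3-dibromo-2-iodo-5-methoxybenzene F3. Iodine–magnesium exchange (i-PrMgCl·LiCl, THF, −40 °C) gives (2,6-dibromo-4-methoxyphenyl)magnesium chloride F4, which is fluorinated with N-fluorobenzenesulfonimide.

Further compounds
F1 | step 9 | 5-bromo-4-(2,5-dibromo-1H-indol-1-yl)-7-methoxy-1H-indole | COc1cc(Br)c(-n2c(Br)cc3cc(Br)ccc32)c2cc[nH]c12
F2 | step 5 | 2,5-dibromo-1-(trimethylsilyl)-1H-indole | C[Si](C)(C)n1c(Br)cc2cc(Br)ccc21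
F3 | step 1 | 1,3-dibromo-2-iodo-5-methoxybenzene | COc1cc(Br)c(I)c(Br)c1
F4 | step 1 | (2,6-dibromo-4-methoxyphenyl)magnesium chloride | COc1cc(Br)c([Mg]Cl)c(Br)c1
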